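## Analysis of the target

The target is a C2-symmetric 2,2'-linked bis(1,4-benzoquinone), a [1,1'-bi(cyclohexa-1,4-diene)]-3,3',6,6'-tetrone in which, with C1/C1' as the ring-joining carbons, each ring carries in order C2–CH2CH2(2-methoxyphenyl), C3=O, C4–OH, C5–CH3 and C6=O, so that every ring position is substituted. There is no stereocentre; the only stereo element is the C1–C1' axis, flanked by four ortho groups (the C2/C2' chains and the C6/C6' carbonyls), and the SMILES leaves it unspecified. Sensitive groups are the two hydroxyquinones (acidic vinylogous acids, redox-active, electrophilic), the C5–CH3 and C2–CH2 groups (quinone-methide tautomerism in base), and two aryl methyl ethers that must survive whatever unveils the C4 hydroxyls. Two things make the synthesis hard: four different substituents must be placed correctly on a hexasubstituted ring (OH beside the carbonyl that neighbours the side chain, CH3 beside the carbonyl that neighbours the junction), and the junction bond between two fully substituted rings is tetra-ortho-substituted. The feature that invites the move is that C2=C1–C1'=C2', with the arylethyl chains on C2/C2', is a 1,4-disubstituted buta-1,3-diene running through both rings. What remains of each ring, C3–C4–C5–C6, is a four-carbon unit with two carbonyl carbons flanking C–O and C–CH3, which is the skeleton of a squarate-derived cyclobutenone. Both quinone rings can therefore be built at once by a twofold electrocyclic ring expansion of a diene-bridged bis(cyclobutenone), which forms C6–C1 and C6'–C1' while the junction bond C1–C1' is already present as the central σ-bond of the diene and, before that, of a 1,3-diyne.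

## Retrosynthetic reasoning

**15 ⇒ 14.** The two C4/C4' hydroxyls are carried as methyl vinylogous esters. The only bonds cut are the two quinone O–CH3 bonds. A methyl group survives organolithium and thermal steps and can be removed by addition–elimination at C4, which cannot touch the aryl methyl ethers.

**14 ⇒ 13 ⇒ 12 (key disconnection).** After adjusting 14 to the bis-hydroquinone 13, the bonds C6–C1 and C6'–C1' are cut. Each ring then falls apart into a cyclobutenone (C3–C4–C5–C6, with C3 as the carbinol carbon and C6 as the ring carbonyl) attached through C3 to C2 of the diene C2=C1–C1'=C2'. The cut is made here because the substitution pattern then follows from connectivity alone. It also means the hindered C1–C1' bond is never formed between two finished rings. The forward reaction has to open both cyclobutenones to dienylketenes and close both six-membered rings onto the diene termini C1 and C1'.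

**12 ⇒ 11 + two molecules of 3.** The bonds C3–C2 and C3'–C2' are cut, giving the 1,4-dimetallated diene 11 and two molecules of cyclobutenedione 3. The forward addition must take place at the carbonyl of 3 next to the methoxy-bearing carbon. That is the inherently more electrophilic one, since the other carbonyl is a vinylogous ester.

**11 ⇒ 10 ⇒ 9.** The two C–Li bonds of 11 are traced to the two C–Te bonds of tellurophene 10. The ring guarantees that both metals sit on the chain-bearing carbons and cis to the central bond. 10 is opened retrosynthetically to diyne 9, because a chalcogenide adds to a conjugated diyne at the two outer alkyne carbons.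

**9 ⇒ two molecules of 8 ⇒ 7 ⇒ 4 + 5.** The C1–C1' bond is cut at the alkyne oxidation level (oxidative homocoupling of two molecules of 8), where it has no steric demand at all. Alkyne 8 comes from its silyl-capped form 7, made by joining the propargylic carbon of 4 to the benzylic carbon of 5.

**3 ⇒ 2 ⇒ 1.** Cyclobutenedione 3 is the methyl adduct 2 of squarate 1 after loss of methanol. This delivers C3–C6 with both oxygens, the methyl group and the masked hydroxyl in one operation.

## Alternatives that were turned down

**Alternative 1: the textbook cut at C1–C1' at the quinone level.**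
- Disconnection: the single bond between the rings.
- Forward key step: oxidative dimerization of monomer A1 (or its hydroquinone) at its only free ring position, by a one-electron oxidant or by acid-promoted hydroquinone-to-quinone addition and re-oxidation.
- Why turned down: the key step forms one σ-bond and nothing else, and A1 still needs its own regiocontrolled synthesis of a pentasubstituted ring. The bond has to be made between two carbons that are each flanked by a carbonyl and an alkyl chain. The ambident hydroxyquinone can couple through oxygen, and the ortho alkyl group can tautomerize to a quinone methide under the oxidizing conditions. The step count is no lower. A variant of it is kept as a fallback only.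

**Alternative 2: the same bond cut at the arene level.**
- Disconnection: C1–C1' as an aryl–aryl bond between two fully O-methylated rings.
- Forward key step: Ullmann homocoupling of iodide A2 to biaryl A3, then oxidative demethylation to the bis-quinone and unveiling of the C4 hydroxyls.
- Why turned down: A2 is a hexasubstituted, di-ortho-substituted, electron-rich iodide, the least favourable case for a reductive homocoupling. It needs a long linear arene synthesis in which each substituent is placed one by one. The late oxidative demethylation exposes the electron-rich anisole side chains and the benzylic positions to the oxidant. The route is roughly twice as long.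

**Alternative 3: twofold ring expansion in the alkynyl mode.**
- Disconnection: the same C6–C1/C6'–C1' cut, but with a diyne linker and the side chains left off.
- Forward key step: twofold addition of a four-carbon diyne dianion to 3 to give A4; thermolysis to the biquinone A5 through ketene/diradical closure; then twofold decarboxylative radical C–H alkylation to attach both arylethyl chains.
- Why turned down: in the alkynyl mode the ring closes through a diradical. An alkyne terminus that stabilizes a radical (here the second alkynyl group) diverts closure to the five-membered alkylidenecyclopentenedione. The key step would build a core lacking eighteen carbons of the target. The chains would then have to be forced in at the two most hindered C–H positions, ortho to the junction. The key step would build less at higher risk.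

Key step: step 6

Assumption: the SMILES gives no descriptor for the hindered C1–C1' axis, so the target is taken as stereochemically unspecified about this axis and no atroposelective control is planned.

## Route

Step 1
Reactants: 1 dimethyl squarate (3,4-dimethoxycyclobut-3-ene-1,2-dione)
Product: 3 3-methoxy-4-methylcyclobut-3-ene-1,2-dione, via methyl carbinol 2 (not isolated)
Conditions: MeLi, THF, −78 °C; aq. NH4Cl; crude 2, conc. HCl (cat.), CH2Cl2, rt
Reagents that add atoms: methyllithium, C[Li]
Why: 1,2-addition of the organolithium to one of the two equivalent carbonyls gives carbinol 2; acid-catalysed ionization of the carbinol and hydrolysis of the methoxy-stabilized cyclobutenyl cation with loss of methanol (allylic transposition) gives the cyclobutenedione, the standard squarate-to-cyclobutenedione sequence.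

Step 2
Reactants: 4 trimethyl(prop-1-yn-1-yl)silane; 5 1-(chloromethyl)-2-methoxybenzene (2-methoxybenzyl chloride)
Product: 7 [4-(2-methoxyphenyl)but-1-yn-1-yl]trimethylsilane, via lithiated silylpropyne 6 (not isolated)
Conditions: n-BuLi, TMEDA, THF, −78 → 0 °C; then 5, −78 °C → rt
Reagents that add atoms: none
Why: Propargylic deprotonation followed by SN2 alkylation with the benzylic chloride; the silyl cap blocks the acetylenic position and biases the ambident propargyl/allenyl anion toward attack through the propargylic carbon.

Step 3
Reactants: 7 [4-(2-methoxyphenyl)but-1-yn-1-yl]trimethylsilane (two molecules are joined; the second one stands on the reagent line)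
Product: 9 1,8-bis(2-methoxyphenyl)octa-3,5-diyne, via terminal alkyne 8 (not isolated)
Conditions: K2CO3 (cat.), MeOH, rt; then CuCl (cat.), TMEDA, air, rt
Reagents that add atoms: [4-(2-methoxyphenyl)but-1-yn-1-yl]trimethylsilane (the second molecule of 7), COc1ccccc1CCC#C[Si](C)(C)C
Why: Methanolysis of the C(sp)–Si bond of 7 liberates alkyne 8, and Glaser–Hay oxidative homocoupling joins two molecules of 8 through their terminal carbons, so that each half of 9 comes from one molecule of 7. The sp–sp bond made here is the future C1–C1' junction, formed while it is sterically free.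

Step 4
Reactants: 9 1,8-bis(2-methoxyphenyl)octa-3,5-diyne
Product: 10 2,5-bis[2-(2-methoxyphenyl)ethyl]tellurophene
Conditions: Te, NaBH4, EtOH, 78 °C (gives NaHTe); then 9, THF/EtOH, 78 °C, Ar
Reagents that add atoms: sodium hydrogen telluride (made in the flask from tellurium and NaBH4), [Na+].[TeH-]
Why: Nucleophilic anti-addition of telluride to an outer alkyne carbon (the developing anion is stabilized by the second alkyne), protonation, and 5-endo attack of the tellurolate on the second alkyne; this is the classical diyne route to 2,5-disubstituted chalcogenophenes, and it fixes tellurium on the two chain-bearing carbons with both C–Te bonds cis to the central C–C bond.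

Step 5
Reactants: 10 2,5-bis[2-(2-methoxyphenyl)ethyl]tellurophene; 3 3-methoxy-4-methylcyclobut-3-ene-1,2-dione (two molecules are taken up, one at each end of the diene; the second one stands on the reagent line)
Product: 12 4,4'-[(3Z,5Z)-1,8-bis(2-methoxyphenyl)octa-3,5-diene-3,6-diyl]bis(4-hydroxy-3-methoxy-2-methylcyclobut-2-en-1-one), via dilithiodiene 11 (not isolated)
Conditions: n-BuLi (2.1 equiv), THF, −78 °C; then cannulation into 3 (2.5 equiv), THF, −78 °C; aq. NH4Cl
Reagents that add atoms: 3-methoxy-4-methylcyclobut-3-ene-1,2-dione (the second molecule of 3), COC1=C(C)C(=O)C1=O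
Why: Twofold tellurium–lithium exchange opens the tellurophene to the 1,4-dilithio-1,3-diene with retention of both alkene geometries, and each of the two alkenyllithium termini then adds 1,2 to one molecule of 3 at the carbonyl that neighbours the methoxy-bearing carbon (the other carbonyl is a deactivated vinylogous ester). Inverse addition into excess 3 favours the second intermolecular addition over attack of the remaining C–Li on the first-formed cyclobutenone. The two carbinol centres form as a meso/racemic mixture, which is of no consequence because both are destroyed in step 6.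

Step 6
Reactants: 12 4,4'-[(3Z,5Z)-1,8-bis(2-methoxyphenyl)octa-3,5-diene-3,6-diyl]bis(4-hydroxy-3-methoxy-2-methylcyclobut-2-en-1-one)
Product: 14 4,4'-dimethoxy-5,5'-dimethyl-2,2'-bis[2-(2-methoxyphenyl)ethyl]-[1,1'-bi(cyclohexa-1,4-diene)]-3,3',6,6'-tetrone, via bis-hydroquinone 13 (not isolated)
Conditions: p-xylene (degassed, high dilution), 138 °C, Ar; then Ag2O, MgSO4, Et2O, rt
Reagents that add atoms: none
Why: Each 4-alkenyl-4-hydroxycyclobutenone of 12 opens thermally by conrotatory 4π-electrocyclic cleavage of the bond between its carbonyl carbon and its carbinol carbon, with the hydroxyl rotating outward so that the dienyl group lies cis to the new ketene. The dienylketene closes by 6π-electrocyclization between the ketene carbon (future C6) and the CH terminus of the adjacent alkene (future C1), the cyclohexa-2,4-dienone enolizes by loss of the C1 hydrogen, and the same sequence at the second cyclobutenone gives 13, which Ag2O oxidizes in the same flask to 14. The closest known reaction type is the thermal ring expansion of 4-alkenyl- and 4-aryl-4-hydroxycyclobutenones to hydroquinones and quinones (Moore–Liebeskind ring expansion), run here twice across one diene. Both six-membered rings close in the pericyclic 6π (disrotatory) mode and not through a diradical, so the five-membered closure that plagues the alkynyl variant has no counterpart. No stereocentre survives: the carbinol centres and the transient sp3 C1 become aromatic carbons, and the C1–C1' axis is left uncontrolled. The substitution pattern is fixed by connectivity, not selectivity: the ketene carbon is the one next to C–CH3 and bonds to C1, so CH3 (C5) ends up beside the carbonyl next to the junction and OCH3 (C4) beside the carbonyl next to the side chain. The selectivities the step does need are outward rotation of hydroxyl (secured by its donor character; inward rotation would lead to a butenolide) and closure onto an alkene terminus with an inward substituent (the second alkenyl unit, then the first-formed aryl ring), which the (3Z,5Z) geometry imposes. The ketene terminus has no inward group, so this penalty should be met by the 138 °C bath, and high dilution suppresses trapping of the ketene by phenolic hydroxyls.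

Step 7
Reactants: 14 4,4'-dimethoxy-5,5'-dimethyl-2,2'-bis[2-(2-methoxyphenyl)ethyl]-[1,1'-bi(cyclohexa-1,4-diene)]-3,3',6,6'-tetrone
Product: 15 4,4'-dihydroxy-5,5'-dimethyl-2,2'-bis[2-(2-methoxyphenyl)ethyl]-[1,1'-bi(cyclohexa-1,4-diene)]-3,3',6,6'-tetrone (CNP0293637.0)
Conditions: NaOH (1 M aq.), MeOH/THF, 0 °C → rt; then 1 M HCl
Reagents that add atoms: sodium hydroxide, [Na+].[OH-]
Why: The quinone methoxy groups are vinylogous esters: hydroxide adds at C4/C4' (β to the C6 carbonyl) and expels methoxide (addition–elimination), the hydroxyquinone is protected as its stabilized anion until acidification, and the aryl methyl ethers are inert to aqueous base.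

## Compound list

1 | dimethyl squarate (3,4-dimethoxycyclobut-3-ene-1,2-dione) | COC1=C(OC)C(=O)C1=O | starting material
2 | 4-hydroxy-2,3-dimethoxy-4-methylcyclobut-2-en-1-one (racemic) | COC1=C(OC)C(C)(O)C1=O | intermediate (not isolated)
3 | 3-methoxy-4-methylcyclobut-3-ene-1,2-dione | COC1=C(C)C(=O)C1=O | intermediate
4 | trimethyl(prop-1-yn-1-yl)silane | CC#C[Si](C)(C)C | starting material
5 | 1-(chloromethyl)-2-methoxybenzene | COc1ccccc1CCl | starting material
6 | [3-(trimethylsilyl)prop-2-yn-1-yl]lithium | [Li]CC#C[Si](C)(C)C | intermediate (not isolated)
7 | [4-(2-methoxyphenyl)but-1-yn-1-yl]trimethylsilane | COc1ccccc1CCC#C[Si](C)(C)C | intermediate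
8 | 1-(but-3-yn-1-yl)-2-methoxybenzene | COc1ccccc1CCC#C | intermediate (not isolated)
9 | 1,8-bis(2-methoxyphenyl)octa-3,5-diyne | COc1ccccc1CCC#CC#CCCc1ccccc1OC | intermediate
10 | 2,5-bis[2-(2-methoxyphenyl)ethyl]tellurophene | COc1ccccc1CCC1=CC=C(CCc2ccccc2OC)[Te]1 | intermediate
11 | (3E,5E)-3,6-dilithio-1,8-bis(2-methoxyphenyl)octa-3,5-diene (each lithium cis to the neighbouring alkene carbon) | [Li]/C(CCc1ccccc1OC)=C\C=C(/[Li])CCc1ccccc1OC | intermediate (not isolated)
12 | 4,4'-[(3Z,5Z)-1,8-bis(2-methoxyphenyl)octa-3,5-diene-3,6-diyl]bis(4-hydroxy-3-methoxy-2-methylcyclobut-2-en-1-one) (meso/racemic mixture at the carbinol carbons) | O=C1C(C)=C(OC)C1(O)/C(CCc2ccccc2OC)=C\C=C(/C1(O)C(OC)=C(C)C1=O)CCc1ccccc1OC | intermediate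
13 | 4,4'-dimethoxy-6,6'-bis[2-(2-methoxyphenyl)ethyl]-3,3'-dimethyl-[1,1'-biphenyl]-2,2',5,5'-tetrol | COc1ccccc1CCc1c(O)c(OC)c(C)c(O)c1-c1c(O)c(C)c(OC)c(O)c1CCc1ccccc1OC | intermediate (not isolated)
14 | 4,4'-dimethoxy-5,5'-dimethyl-2,2'-bis[2-(2-methoxyphenyl)ethyl]-[1,1'-bi(cyclohexa-1,4-diene)]-3,3',6,6'-tetrone | COc1ccccc1CCC1=C(C2=C(CCc3ccccc3OC)C(=O)C(OC)=C(C)C2=O)C(=O)C(C)=C(OC)C1=O | intermediate
15 | 4,4'-dihydroxy-5,5'-dimethyl-2,2'-bis[2-(2-methoxyphenyl)ethyl]-[1,1'-bi(cyclohexa-1,4-diene)]-3,3',6,6'-tetrone | COc1ccccc1CCC1=C(C2=C(CCc3ccccc3OC)C(=O)C(O)=C(C)C2=O)C(=O)C(C)=C(O)C1=O | target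

## Step count and least certain steps

Total step count: 7. Longest linear sequence: 6 steps (steps 2–7, from 4 and 5); step 1 is a one-step branch that supplies 3.

**Step 6 (key step).** What may go wrong: the 6π closure is retarded by the inward substituent that the (3Z,5Z) geometry places on the alkene terminus. This is most severe in the second closure, where the inward group is the first-formed aryl ring and the tetra-ortho-substituted junction is set up. The reversibly formed ketene can then drain away through inward rotation of hydroxyl followed by lactonization, or through addition of phenolic hydroxyls. Fallback: build the rings one at a time on an alkene terminus with no inward substituent and make the junction last; it sets out from 8 (isolated after the K2CO3/MeOH stage of step 3) and 3, and comes back at 13 and 14. Markovnikov hydrobromination of 8 (Et4N HBr2, CH2Cl2) should give 1-(3-bromobut-3-en-1-yl)-2-methoxybenzene F1. Bromine–lithium exchange (t-BuLi, −78 °C) should give [4-(2-methoxyphenyl)but-1-en-2-yl]lithium F2, which adds to 3 to give 4-hydroxy-3-methoxy-4-[4-(2-methoxyphenyl)but-1-en-2-yl]-2-methylcyclobut-2-en-1-one F3. Thermolysis (toluene, 110 °C) should give 3-methoxy-5-[2-(2-methoxyphenyl)ethyl]-2-methylbenzene-1,4-diol F4, since the alkene terminus is now CH2. Half of F4 is oxidized (Ag2O) to 3-methoxy-5-[2-(2-methoxyphenyl)ethyl]-2-methylcyclohexa-2,5-diene-1,4-dione F5. Acid-promoted conjugate addition of F4 to F5 (BF3·OEt2, CH2Cl2), each through its only free ring position, should give 13, which is oxidized to 14 as in the second stage of step 6.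

**Step 5.** What may go wrong: after the first addition the second C–Li, held cis by the diene geometry, can add to the remaining vinylogous-ester carbonyl of its own cyclobutenone, or displace the alkoxide, faster than it finds a second molecule of 3. Competing addition of excess butyllithium to 3 is a lesser concern. Fallback: never generate a carbanion next to a cyclobutenone, make both C3–C2 bonds by palladium-catalysed coupling and introduce the C3 oxygen last; it sets out from 11 and 3 and comes back at 14. 11 is quenched with Me3SnCl to [(3Z,5Z)-1,8-bis(2-methoxyphenyl)octa-3,5-diene-3,6-diyl]bis(trimethylstannane) F6. 3 is reduced at its ketone carbonyl (LiAlH(Ot-Bu)3, THF, −78 °C) to 4-hydroxy-3-methoxy-2-methylcyclobut-2-en-1-one F7 and converted (SOCl2, cat. DMF, CH2Cl2) into 4-chloro-3-methoxy-2-methylcyclobut-2-en-1-one F8. Twofold Stille coupling of F6 with F8 ((PhCN)2PdCl2, tri(2-furyl)phosphine, dioxane, 50 → 100 °C) should give 4-dienylcyclobutenones that ring-expand in the same flask to 4,4'-dimethoxy-6,6'-bis[2-(2-methoxyphenyl)ethyl]-3,3'-dimethyl-[1,1'-biphenyl]-2,2'-diol F9. Oxidation of each phenol at its free para position (potassium nitrosodisulfonate K2NO(SO3)2, KH2PO4, acetone/H2O) should give 14.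

**Step 4.** What may go wrong: slow addition of telluride to a diyne activated only by alkyl groups, so that mono-addition, reduction or oligomerization of the diyne and air oxidation of the tellurium species compete with ring closure. Fallback: use tin in place of tellurium and make the central bond by alkene homocoupling instead of carrying it in from the diyne; it sets out from 8 (isolated as above) and comes back at 11. Syn-distannylation of 8 (Me3SnSnMe3, Pd(PPh3)4 cat., THF, 65 °C) should give (Z)-[4-(2-methoxyphenyl)but-1-ene-1,2-diyl]bis(trimethylstannane) F10. Oxidative homocoupling at the less hindered terminal C–Sn bond (CuCl, DMF, rt) should give [(3Z,5Z)-1,8-bis(2-methoxyphenyl)octa-3,5-diene-3,6-diyl]bis(trimethylstannane) F6, with each remaining tin cis to the new central bond. Tin–lithium exchange (MeLi, 2 equiv, THF, −78 °C) then gives 11 free of tellurium.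

**Step 7.** What may go wrong: in aqueous base the C5–CH3 and C2–CH2 groups can tautomerize to quinone methides and condense, and the biquinone can undergo redox side reactions, before the slower addition–elimination at the hindered C4 is complete. Fallback: exchange under neutral conditions, then hydrolyse in acid; it sets out from 14 and comes back at 15. Pyrrolidine (MeOH, rt) should displace both quinone methoxy groups by addition–elimination to give 5,5'-dimethyl-2,2'-bis[2-(2-methoxyphenyl)ethyl]-4,4'-di(pyrrolidin-1-yl)-[1,1'-bi(cyclohexa-1,4-diene)]-3,3',6,6'-tetrone F11. Aqueous acid (2 M HCl, dioxane, 60 °C) should hydrolyse the vinylogous amides of F11 to 15 without exposing the quinone to base.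

## Further compounds

F1 | step 6 | 1-(3-bromobut-3-en-1-yl)-2-methoxybenzene | C=C(Br)CCc1ccccc1OC
F2 | step 6 | [4-(2-methoxyphenyl)but-1-en-2-yl]lithium | [Li]C(=C)CCc1ccccc1OC
F3 | step 6 | 4-hydroxy-3-methoxy-4-[4-(2-methoxyphenyl)but-1-en-2-yl]-2-methylcyclobut-2-en-1-one (racemic) | C=C(CCc1ccccc1OC)C1(O)C(OC)=C(C)C1=O
F4 | step 6 | 3-methoxy-5-[2-(2-methoxyphenyl)ethyl]-2-methylbenzene-1,4-diol | COc1ccccc1CCc1cc(O)c(C)c(OC)c1O
F5 | step 6 | 3-methoxy-5-[2-(2-methoxyphenyl)ethyl]-2-methylcyclohexa-2,5-diene-1,4-dione | COc1ccccc1CCC1=CC(=O)C(C)=C(OC)C1=O
F6 | step 5 | [(3Z,5Z)-1,8-bis(2-methoxyphenyl)octa-3,5-diene-3,6-diyl]bis(trimethylstannane) | C[Sn](C)(C)/C(CCc1ccccc1OC)=C\C=C(/[Sn](C)(C)C)CCc1ccccc1OC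
F7 | step 5 | 4-hydroxy-3-methoxy-2-methylcyclobut-2-en-1-one (racemic) | O=C1C(C)=C(OC)C1O
F8 | step 5 | 4-chloro-3-methoxy-2-methylcyclobut-2-en-1-one (racemic) | O=C1C(C)=C(OC)C1Cl
F9 | step 5 | 4,4'-dimethoxy-6,6'-bis[2-(2-methoxyphenyl)ethyl]-3,3'-dimethyl-[1,1'-biphenyl]-2,2'-diol | COc1ccccc1CCc1cc(OC)c(C)c(O)c1-c1c(O)c(C)c(OC)cc1CCc1ccccc1OC
F10 | step 4 | (Z)-[4-(2-methoxyphenyl)but-1-ene-1,2-diyl]bis(trimethylstannane) | C[Sn](C)(C)/C=C(\[Sn](C)(C)C)CCc1ccccc1OC
F11 | step 7 | 5,5'-dimethyl-2,2'-bis[2-(2-methoxyphenyl)ethyl]-4,4'-di(pyrrolidin-1-yl)-[1,1'-bi(cyclohexa-1,4-diene)]-3,3',6,6'-tetrone | COc1ccccc1CCC1=C(C2=C(CCc3ccccc3OC)C(=O)C(N3CCCC3)=C(C)C2=O)C(=O)C(C)=C(N2CCCC2)C1=O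
A1 | alternative 1 | 2-hydroxy-6-[2-(2-methoxyphenyl)ethyl]-3-methylcyclohexa-2,5-diene-1,4-dione | COc1ccccc1CCC1=CC(=O)C(C)=C(O)C1=O
A2 | alternative 2 | 1-iodo-2,4,5-trimethoxy-6-[2-(2-methoxyphenyl)ethyl]-3-methylbenzene | COc1ccccc1CCc1c(I)c(OC)c(C)c(OC)c1OC
A3 | alternative 2 | 2,2',4,4',5,5'-hexamethoxy-6,6'-bis[2-(2-methoxyphenyl)ethyl]-3,3'-dimethyl-1,1'-biphenyl | COc1ccccc1CCc1c(OC)c(OC)c(C)c(OC)c1-c1c(OC)c(C)c(OC)c(OC)c1CCc1ccccc1OC
A4 | alternative 3 | 4,4'-(buta-1,3-diyne-1,4-diyl)bis(4-hydroxy-3-methoxy-2-methylcyclobut-2-en-1-one) | O=C1C(C)=C(OC)C1(O)C#CC#CC1(O)C(OC)=C(C)C1=O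
A5 | alternative 3 | 4,4'-dimethoxy-5,5'-dimethyl-[1,1'-bi(cyclohexa-1,4-diene)]-3,3',6,6'-tetrone | COC1=C(C)C(=O)C(=CC1=O)C1=CC(=O)C(OC)=C(C)C1=O
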